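**The trap.** Read by itself, the target column flatters the richer recipe: at 2.50 min the teal run holds 37.4 % and the ochre run 28.1 %, and I might conclude that teal wastes less.

| flask | starting material | free catalyst | remark | time |
|---|---|---|---|---|
| ochre | 0.10 M (fed, over 15 s) | 2.5 mol% | run made earlier; the fed solution adds 0.20 times the starting volume |  |
| teal | 0.10 M (fed, over 15 s) | 3.8 mol% | run made earlier; the fed solution adds 0.20 times the starting volume |  |
| flask | 0.10 M (fed, over 15 s) | 5 mol% | the fed solution adds 0.20 times the starting volume | 4.0 min |

- ochre (time / min: target / %, starting material / %): 0.667: 11.2, 85.1; 1.33: 19.3, 67.3; 2.50: 28.1, 39.3; 5.00: 32.7, 6.6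
- teal (time / min: target / %, starting material / %): 0.667: 15.0, 78.3; 1.33: 28.3, 53.6; 2.50: 37.4, 20.6; 5.00: 34.7, 1.0

(readings scatter by 0.5 percentage points)

1. when, up to 4.0 min, the flask holds most target
2. the amount of target, in percent of the starting material charged, at that time
3. earliest time at which at least nineteen twentieths of that best amount are there, in min
4. latest time at which they still are, in min

- every charge counts on the volume at the start, and the solution that is fed holds the whole dose
- what was read earlier has a scatter of 0.5 percentage points, one standard deviation

**The ledger.** I book every mole of starting material, the limiting reagent, under one of three entries: still there, target, or gone elsewhere. At 2.50 min the ochre run books 39.3 %, 28.1 % and 32.6 %. Target divided by all the starting material consumed I call the kept share, the overall selectivity. At 2.50 min it is 0.463 in ochre and 0.471 in teal, so I carry the mean, 0.467. At 5.00 min the two runs average 0.350. So in these two runs the kept share follows the clock, and at 2.50 min teal's extra target goes with extra consumption.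

**My reckoning.** I scale consumption by loading times time. The flask at 5 mol% for 2.50 min matches the ochre run at 2.5 mol% for 5.00 min, so I book 6.6 % still there. For the flask I then book 43.6 % target. Beyond that time I book at most that 6.6 % still to consume in the flask, while the kept share read from the runs falls, so I place the peak near 2.50 min.

**The forecast.** Its best amount stands a little below my figure: 42 % at 2.6 min, with the window from 1.9 min to 3.4 min, reached by “Balancing formation against loss”.

**The flask.** It peaks at 2.44 min with 42.6 %, and the window runs from 1.85 min to 3.22 min.

    catalyst intermediate A → catalyst intermediate B (k = 0.560 s⁻¹)
    catalyst intermediate B → free catalyst + target (k = 0.350 s⁻¹)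
    starting material + target → side product (k = 0.110 M⁻¹ s⁻¹)
    starting material + free catalyst → catalyst intermediate A (k = 5.90 M⁻¹ s⁻¹)
    target + free catalyst ⇌ isomer of the product + free catalyst, rate k5*[free catalyst]*[target] forward; the back reaction follows from the equilibrium constant (K = 1.10, k = 2.20 M⁻¹ s⁻¹)

**The neighbour.** In this flask at 2.44 min the kept share comes to 0.482, and the gap holds side product 27.8 %, which counts as two in each percentage, and isomer of the product 17.0 %. Now take the neighbouring flask at 3 mol% free catalyst. For 4.00 min the runs put the kept share at 0.397, read between 2.50 min and 5.00 min. That neighbour has 9.1 % of its starting material left, so the share gives 36.1 % target. That neighbour holds 36.0 %.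

All runs are simulated for an exercise.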